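**Plan**

- Feature: O1, C2, C3, C4 and the C4-methyl carbon of the oxolane are the ring oxygen, C5, C4, C3 and the carbonyl carbon C2 of a 5-aryl furan-2(5H)-one carrying aryl A (3-benzyloxy-4,5-dimethoxyphenyl; the free phenol in the target). C5 of the target, with aryl B (3,4,5-trimethoxyphenyl), is an aldehyde carbon.
- Retrosynthesis: cut O1–C5 (benzylic ether), return the C4 methyl to a lactone carbonyl, then cut C4–C5 (aldol) and C3–CH3 (conjugate addition) in one operation. This leaves the (S)-butenolide, a methyl cuprate and 3,4,5-trimethoxybenzaldehyde; the butenolide goes back to the aryl aldehyde and methyl propiolate.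
- Forward: the butenolide ring is made first (steps 1–3); both C–C bonds are then attached without ring formation (step 4); the lactone is opened reductively and its carbonyl carbon taken to CH3 (steps 5–7); the oxolane closes last by acid-mediated benzylic etherification (step 8), followed by debenzylation (step 9).
- Stereochemistry: C2 comes from a zinc–ProPhenol alkynylation. C3 and C4 come from two anti additions across the butenolide, relayed from C2 (the trans,trans lactone becomes the cis-3,4-dimethyl pattern once the carbonyl is a methyl). C5 settles trans to the C4 methyl in the cationic ring closure.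

Key step: step 4

Assumption: (S,S)-ProPhenol is taken to give the (R)-carbinol 4 (otherwise the (R,R)-ligand is used), and the aldol carbinol centre of 9 is expected as an epimer mixture, so compounds 9–14 are drawn as the epimer that already matches C5 of the target while the other epimer is carried through the same steps and converges in step 8.

**Step 1**
Reactants: 1 3-hydroxy-4,5-dimethoxybenzaldehyde
Product: 2 3-(benzyloxy)-4,5-dimethoxybenzaldehyde
Conditions: BnBr, K2CO3, DMF, rt
Reagents that add atoms: benzyl bromide, BrCc1ccccc1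
Why: Williamson ether synthesis, in which the phenoxide is O-alkylated by the benzylic bromide while the aldehyde is untouched; no stereocenter is formed.

**Step 2**
Reactants: 2 3-(benzyloxy)-4,5-dimethoxybenzaldehyde; 3 methyl propiolate
Product: 4 methyl (R)-4-[3-(benzyloxy)-4,5-dimethoxyphenyl]-4-hydroxybut-2-ynoate
Conditions: (S,S)-ProPhenol [2,6-bis{[(S)-2-(hydroxydiphenylmethyl)pyrrolidin-1-yl]methyl}-4-methylphenol] (20 mol%), Me2Zn (3 equiv), Ph3P=O (40 mol%), 3 (3 equiv), toluene, 4 °C; aq NH4Cl
Reagents that add atoms: none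
Why: Dinuclear zinc–ProPhenol catalysed asymmetric alkynylation of an aldehyde, in which Me2Zn turns the propiolate into its zinc alkynylide and the chiral bimetallic pocket binds aldehyde and alkynylide so that only one carbonyl face is attacked, setting the carbinol stereocenter that becomes C2 of the target.

**Step 3**
Reactants: 4 methyl (R)-4-[3-(benzyloxy)-4,5-dimethoxyphenyl]-4-hydroxybut-2-ynoate
Product: 6 (S)-5-[3-(benzyloxy)-4,5-dimethoxyphenyl]furan-2(5H)-one, via Z-hydroxy enoate 5 (not isolated)
Conditions: H2 (1 atm), Pd/CaCO3 poisoned with Pb(OAc)2, quinoline (cat.), EtOAc, rt; then PPTS (cat.), CH2Cl2, rt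
Reagents that add atoms: none
Why: Lindlar semihydrogenation delivers the Z-enoate by syn addition of hydrogen, which places the hydroxyl next to the ester so that lactonization with loss of methanol follows; the stereocenter is not touched and its descriptor changes from R to S only because the CIP ranking of its substituents changes.

**Step 4**
Reactants: 6 (S)-5-[3-(benzyloxy)-4,5-dimethoxyphenyl]furan-2(5H)-one; 7 3,4,5-trimethoxybenzaldehyde
Product: 9 (3R,4S,5S)-5-[3-(benzyloxy)-4,5-dimethoxyphenyl]-3-[(R)-hydroxy(3,4,5-trimethoxyphenyl)methyl]-4-methyloxolan-2-one, via lithium enolate 8 (not isolated)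
Conditions: Me2CuLi (1.3 equiv, from MeLi and CuI), Et2O, −78 °C; then 7 (1.5 equiv) in THF, −78 °C; aq NH4Cl quench at −78 °C
Reagents that add atoms: lithium dimethylcuprate, [Li+].C[Cu-]C
Why: The Gilman reagent adds its methyl to C4 of the enoate (π-complex, trivalent copper β-adduct, reductive elimination) to give lithium enolate 8, whose C3 then attacks the carbonyl of 7 in an aldol addition, so that C4–CH3 and C3–CH(OH)Ar form in one flask. The closest known reaction type is the tandem conjugate addition–aldol (three-component) coupling of organocuprates and aldehydes with cycloalkenones and 5-substituted butenolides. No ring is closed. The C4 stereocenter is controlled by the C5 aryl group, which shields one face of the flat butenolide so that methyl enters anti to it, and the C3 stereocenter by the new C4 methyl, the enolate being attacked anti to it, which gives the trans,trans lactone that is also the more stable one. The carbinol stereocenter is governed only by the aldol transition state of the ring-locked E(O)-enolate and is the weakly controlled one, which is tolerated because step 8 resets it. The step needs 1,4-addition to win over 1,2-addition and over removal of the acidic benzylic C5–H, which the soft, weakly basic cuprate at −78 °C secures, and it needs the enolate to be captured before it equilibrates, which addition of 7 at −78 °C directly after the cuprate and a cold quench secure.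

**Step 5**
Reactants: 9 (3R,4S,5S)-5-[3-(benzyloxy)-4,5-dimethoxyphenyl]-3-[(R)-hydroxy(3,4,5-trimethoxyphenyl)methyl]-4-methyloxolan-2-one
Product: 10 (1S,2S,3S,4R)-1-[3-(benzyloxy)-4,5-dimethoxyphenyl]-3-(hydroxymethyl)-2-methyl-4-(3,4,5-trimethoxyphenyl)butane-1,4-diol
Conditions: LiAlH4 (3 equiv), THF, 0 °C; aq NaOH work-up
Reagents that add atoms: none
Why: Hydride reduction of a lactone to the diol, which at 0 °C should be faster than retro-aldol cleavage of the aluminium alkoxide formed from the free hydroxyl and leaves all four stereocenters untouched.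

**Step 6**
Reactants: 10 (1S,2S,3S,4R)-1-[3-(benzyloxy)-4,5-dimethoxyphenyl]-3-(hydroxymethyl)-2-methyl-4-(3,4,5-trimethoxyphenyl)butane-1,4-diol
Product: 12 (1S,2S,3S,4R)-1-[3-(benzyloxy)-4,5-dimethoxyphenyl]-2-methyl-3-(tosyloxymethyl)-4-(3,4,5-trimethoxyphenyl)-1,4-bis(triethylsilyloxy)butane, via primary monotosylate 11 (not isolated)
Conditions: TsCl (1.1 equiv), Et3N, Me3N·HCl (cat.), CH2Cl2, 0 °C; then 2,6-lutidine, TESOTf (3 equiv), −40 → 0 °C
Reagents that add atoms: 4-methylbenzenesulfonyl chloride, Cc1ccc(cc1)S(=O)(=O)Cl; triethylsilyl trifluoromethanesulfonate, CC[Si](CC)(CC)OS(=O)(=O)C(F)(F)F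
Why: Chemoselective sulfonylation of the single primary hydroxyl over two hindered secondary benzylic ones, followed in the same flask by silyl ether formation at both benzylic hydroxyls, which removes the 1,4-related nucleophile before it can displace the tosylate to form an unwanted oxolane.

**Step 7**
Reactants: 12 (1S,2S,3S,4R)-1-[3-(benzyloxy)-4,5-dimethoxyphenyl]-2-methyl-3-(tosyloxymethyl)-4-(3,4,5-trimethoxyphenyl)-1,4-bis(triethylsilyloxy)butane
Product: 13 (1S,2S,3R,4R)-1-[3-(benzyloxy)-4,5-dimethoxyphenyl]-2,3-dimethyl-4-(3,4,5-trimethoxyphenyl)-1,4-bis(triethylsilyloxy)butane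
Conditions: LiBHEt3 (4 equiv), THF, 0 °C → rt
Reagents that add atoms: none
Why: SN2 displacement of a primary tosylate by the triethylborohydride, which turns the former lactone carbonyl carbon into the second methyl group while silyl ethers, benzyl ether and all stereocenters stay as they are (the descriptor at C3 changes only through the CIP ranking).

**Step 8**
Reactants: 13 (1S,2S,3R,4R)-1-[3-(benzyloxy)-4,5-dimethoxyphenyl]-2,3-dimethyl-4-(3,4,5-trimethoxyphenyl)-1,4-bis(triethylsilyloxy)butane
Product: 15 (2S,3S,4R,5R)-2-[3-(benzyloxy)-4,5-dimethoxyphenyl]-3,4-dimethyl-5-(3,4,5-trimethoxyphenyl)oxolane, via diol 14 (not isolated)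
Conditions: TFA (10 equiv), wet CH2Cl2, 0 °C → rt
Reagents that add atoms: none
Why: Acid cleaves the triethylsilyl ethers and then ionizes a benzylic hydroxyl to an aryl-stabilized cation that the other hydroxyl captures in a 5-exo cyclodehydration of a 1,4-diaryl-1,4-diol; because the benzylic C–O bonds of the product can re-ionize under the acid while C3 and C4 cannot change, each aryl group should settle trans to its neighbouring methyl, which fixes C5 and keeps C2 for either carbinol epimer.

**Step 9**
Reactants: 15 (2S,3S,4R,5R)-2-[3-(benzyloxy)-4,5-dimethoxyphenyl]-3,4-dimethyl-5-(3,4,5-trimethoxyphenyl)oxolane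
Product: 16 5-[(2S,3S,4R,5R)-3,4-dimethyl-5-(3,4,5-trimethoxyphenyl)oxolan-2-yl]-2,3-dimethoxyphenol
Conditions: H2 (1 atm), 10% Pd/C, EtOAc, rt
Reagents that add atoms: none
Why: Catalytic hydrogenolysis of an aryl benzyl ether, which is much faster than cleavage of the secondary benzylic C–O bonds of the oxolane in a neutral solvent and touches no stereocenter.

**Compound list**

1 | 3-hydroxy-4,5-dimethoxybenzaldehyde | COc1cc(C=O)cc(O)c1OC | starting material
2 | 3-(benzyloxy)-4,5-dimethoxybenzaldehyde | COc1cc(C=O)cc(OCc2ccccc2)c1OC | intermediate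
3 | methyl propiolate | C#CC(=O)OC | starting material
4 | methyl (R)-4-[3-(benzyloxy)-4,5-dimethoxyphenyl]-4-hydroxybut-2-ynoate | COc1cc([C@H](C#CC(=O)OC)O)cc(OCc2ccccc2)c1OC | intermediate
5 | methyl (2Z,4S)-4-[3-(benzyloxy)-4,5-dimethoxyphenyl]-4-hydroxybut-2-enoate (not isolated) | COc1cc([C@H](/C=C\C(=O)OC)O)cc(OCc2ccccc2)c1OC | intermediate
6 | (S)-5-[3-(benzyloxy)-4,5-dimethoxyphenyl]furan-2(5H)-one | COc1cc([C@H]2OC(=O)C=C2)cc(OCc3ccccc3)c1OC | intermediate
7 | 3,4,5-trimethoxybenzaldehyde | COc1cc(C=O)cc(OC)c1OC | starting material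
8 | lithium (4S,5S)-5-[3-(benzyloxy)-4,5-dimethoxyphenyl]-4-methyl-4,5-dihydrofuran-2-olate (not isolated) | COc1cc([C@H]2OC([O-])=C[C@@H]2C)cc(OCc3ccccc3)c1OC.[Li+] | intermediate
9 | (3R,4S,5S)-5-[3-(benzyloxy)-4,5-dimethoxyphenyl]-3-[(R)-hydroxy(3,4,5-trimethoxyphenyl)methyl]-4-methyloxolan-2-one | COc1cc([C@H]2OC(=O)[C@@H]([C@@H](O)c3cc(OC)c(OC)c(OC)c3)[C@@H]2C)cc(OCc4ccccc4)c1OC | intermediate
10 | (1S,2S,3S,4R)-1-[3-(benzyloxy)-4,5-dimethoxyphenyl]-3-(hydroxymethyl)-2-methyl-4-(3,4,5-trimethoxyphenyl)butane-1,4-diol | COc1cc([C@@H](O)[C@@H](C)[C@@H](CO)[C@@H](O)c2cc(OC)c(OC)c(OC)c2)cc(OCc3ccccc3)c1OC | intermediate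
11 | (1S,2S,3S,4R)-1-[3-(benzyloxy)-4,5-dimethoxyphenyl]-2-methyl-3-(tosyloxymethyl)-4-(3,4,5-trimethoxyphenyl)butane-1,4-diol (not isolated) | COc1cc([C@@H](O)[C@@H](C)[C@@H](COS(=O)(=O)c4ccc(C)cc4)[C@@H](O)c2cc(OC)c(OC)c(OC)c2)cc(OCc3ccccc3)c1OC | intermediate
12 | (1S,2S,3S,4R)-1-[3-(benzyloxy)-4,5-dimethoxyphenyl]-2-methyl-3-(tosyloxymethyl)-4-(3,4,5-trimethoxyphenyl)-1,4-bis(triethylsilyloxy)butane | COc1cc([C@@H](O[Si](CC)(CC)CC)[C@@H](C)[C@@H](COS(=O)(=O)c4ccc(C)cc4)[C@@H](O[Si](CC)(CC)CC)c2cc(OC)c(OC)c(OC)c2)cc(OCc3ccccc3)c1OC | intermediate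
13 | (1S,2S,3R,4R)-1-[3-(benzyloxy)-4,5-dimethoxyphenyl]-2,3-dimethyl-4-(3,4,5-trimethoxyphenyl)-1,4-bis(triethylsilyloxy)butane | COc1cc([C@@H](O[Si](CC)(CC)CC)[C@@H](C)[C@@H](C)[C@@H](O[Si](CC)(CC)CC)c2cc(OC)c(OC)c(OC)c2)cc(OCc3ccccc3)c1OC | intermediate
14 | (1S,2S,3R,4R)-1-[3-(benzyloxy)-4,5-dimethoxyphenyl]-2,3-dimethyl-4-(3,4,5-trimethoxyphenyl)butane-1,4-diol (not isolated) | COc1cc([C@@H](O)[C@@H](C)[C@@H](C)[C@@H](O)c2cc(OC)c(OC)c(OC)c2)cc(OCc3ccccc3)c1OC | intermediate
15 | (2S,3S,4R,5R)-2-[3-(benzyloxy)-4,5-dimethoxyphenyl]-3,4-dimethyl-5-(3,4,5-trimethoxyphenyl)oxolane | COc1cc([C@H]2O[C@@H](c3cc(OC)c(OC)c(OC)c3)[C@H](C)[C@@H]2C)cc(OCc4ccccc4)c1OC | intermediate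
16 | 5-[(2S,3S,4R,5R)-3,4-dimethyl-5-(3,4,5-trimethoxyphenyl)oxolan-2-yl]-2,3-dimethoxyphenol | COc1cc([C@H]2O[C@@H](c3cc(OC)c(OC)c(OC)c3)[C@H](C)[C@@H]2C)cc(O)c1OC | target

**Step count and risks**

Total step count: 9. Longest linear sequence: 9 steps, from 1 to 16 (3 and 7 are bought).

Steps most likely to fail:

Step 4. The cuprate may remove the acidic benzylic C5–H instead of adding, which would erode the enantiomeric purity, or the enolate may exchange a proton or fail to capture the electron-rich aldehyde, leaving only the conjugate adduct. The fallback separates the two bond formations. It sets out from 6: Me2CuLi in Et2O at −78 °C with a proton quench should give the isolated trans lactone (4S,5S)-5-[3-(benzyloxy)-4,5-dimethoxyphenyl]-4-methyloxolan-2-one F1. Its enolate is then made on its own with LiN(iPr)2 in THF at −78 °C, transmetalated with ZnCl2 and treated with 7, again with attack anti to the C4 methyl. The sequence comes back to the route at 9.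

Step 6. The 1,4-related benzylic hydroxyl may displace the fresh primary tosylate before it is silylated (closure to an unwanted oxolane), or a benzylic hydroxyl may be sulfonylated and ionize. The fallback differentiates the hydroxyls by protecting groups and never has a free hydroxyl beside a leaving group. It sets out from 10: TESOTf and 2,6-lutidine should give (1S,2S,3S,4R)-1-[3-(benzyloxy)-4,5-dimethoxyphenyl]-2-methyl-1,4-bis(triethylsilyloxy)-3-[(triethylsilyloxy)methyl]-4-(3,4,5-trimethoxyphenyl)butane F2. HF·pyridine buffered with pyridine in THF at 0 °C should remove only the primary silyl group to give (1S,2S,3S,4R)-1-[3-(benzyloxy)-4,5-dimethoxyphenyl]-3-(hydroxymethyl)-2-methyl-4-(3,4,5-trimethoxyphenyl)-1,4-bis(triethylsilyloxy)butane F3. Appel iodination (I2, PPh3, imidazole) should then give (1S,2S,3R,4R)-1-[3-(benzyloxy)-4,5-dimethoxyphenyl]-3-(iodomethyl)-2-methyl-4-(3,4,5-trimethoxyphenyl)-1,4-bis(triethylsilyloxy)butane F4, and LiBHEt3 should reduce the iodide. The sequence comes back to the route at 13.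

Step 8. Under the strong acid the benzylic cation may alkylate the other electron-rich arene (aryltetralin formation) or lose a proton to a styrene, or the benzylic epimers may not equilibrate fully to the all-trans aryl/methyl arrangement.

**Further compounds**

F1 | step 4 | (4S,5S)-5-[3-(benzyloxy)-4,5-dimethoxyphenyl]-4-methyloxolan-2-one | COc1cc([C@H]2OC(=O)C[C@@H]2C)cc(OCc3ccccc3)c1OC
F2 | step 6 | (1S,2S,3S,4R)-1-[3-(benzyloxy)-4,5-dimethoxyphenyl]-2-methyl-1,4-bis(triethylsilyloxy)-3-[(triethylsilyloxy)methyl]-4-(3,4,5-trimethoxyphenyl)butane | COc1cc([C@@H](O[Si](CC)(CC)CC)[C@@H](C)[C@@H](CO[Si](CC)(CC)CC)[C@@H](O[Si](CC)(CC)CC)c2cc(OC)c(OC)c(OC)c2)cc(OCc3ccccc3)c1OC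
F3 | step 6 | (1S,2S,3S,4R)-1-[3-(benzyloxy)-4,5-dimethoxyphenyl]-3-(hydroxymethyl)-2-methyl-4-(3,4,5-trimethoxyphenyl)-1,4-bis(triethylsilyloxy)butane | COc1cc([C@@H](O[Si](CC)(CC)CC)[C@@H](C)[C@@H](CO)[C@@H](O[Si](CC)(CC)CC)c2cc(OC)c(OC)c(OC)c2)cc(OCc3ccccc3)c1OC
F4 | step 6 | (1S,2S,3R,4R)-1-[3-(benzyloxy)-4,5-dimethoxyphenyl]-3-(iodomethyl)-2-methyl-4-(3,4,5-trimethoxyphenyl)-1,4-bis(triethylsilyloxy)butane | COc1cc([C@@H](O[Si](CC)(CC)CC)[C@@H](C)[C@@H](CI)[C@@H](O[Si](CC)(CC)CC)c2cc(OC)c(OC)c(OC)c2)cc(OCc3ccccc3)c1OC
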